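**Strategy.** The 14-membered carbocycle is closed at the C4–C5 bond. The trans C3–C4 oxirane on that ring is read as the retron of an (E)-C3=C4 olefin, so the methyl-bearing C4 becomes the sp2 carbon of an alkenyl iodide and the ring methylene C5 an sp3 alkylzinc. One intramolecular Negishi coupling joins them, closes the macrocycle and transfers the pre-set E geometry, which a catalyst-controlled epoxidation then turns into the trans-epoxide. The precursor is an open-chain α-methylene-γ-butyrolactone with an (E)-3-iodobut-2-enyl arm on C1 and an ω-iodoalkyl chain on C14, assembled from (S)-citronellal, (R)-α-hydroxy-γ-butyrolactone, pent-3-yn-1-ol and methyl propiolate.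

Key step: step 20

Remark (numbering): cembrane numbering is used: C1 = lactone CH bearing the C2H2 arm; C3–C4 = oxirane carbons (C4 carries the methyl); C5, C6 = CH2; C7 = CHOH; C8 = C(=CH2); C9–C11 = CH2; C12 = CHCH3; C13 = CHOH; C14 = lactone O–CH; C15(=C17H2)–C16(=O) = methylene-lactone carbons.

**Fragment A (C9–C14)**

Step 1
Reactants: 1 (S)-citronellal
Product: 3 (2R,3S)-3,7-dimethyl-2-[(phenylamino)oxy]oct-6-en-1-ol, via α-anilinooxy aldehyde 2 (not isolated)
Conditions: PhNO, L-proline (20 mol%), DMSO, rt; then NaBH4, MeOH, 0 °C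
Reagents that add atoms: nitrosobenzene, O=Nc1ccccc1
Why: Proline-catalysed α-aminoxylation (enamine attack on the nitroso oxygen) should set C13 as R under catalyst control, independent of the C12 centre, and in situ borohydride reduction secures the labile α-oxy aldehyde.

Step 2
Reactants: 3 (2R,3S)-3,7-dimethyl-2-[(phenylamino)oxy]oct-6-en-1-ol
Product: 4 (2R,3S)-3,7-dimethyloct-6-ene-1,2-diol
Conditions: Zn dust, AcOH, THF, rt
Reagents that add atoms: none
Why: Reductive N–O cleavage by zinc in acetic acid should free the secondary alcohol without touching C12, C13 or the olefin.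

Step 3
Reactants: 4 (2R,3S)-3,7-dimethyloct-6-ene-1,2-diol
Product: 5 (4R)-2,2-dimethyl-4-[(2S)-6-methylhept-5-en-2-yl]-1,3-dioxolane
Conditions: Me2C(OMe)2, PPTS (cat.), CH2Cl2, rt
Reagents that add atoms: 2,2-dimethoxypropane, COC(C)(C)OC
Why: Acid-catalysed transketalisation (acetonide formation) protects the C13/C14 diol for the organometallic steps and affects no stereocentre.

Step 4
Reactants: 5 (4R)-2,2-dimethyl-4-[(2S)-6-methylhept-5-en-2-yl]-1,3-dioxolane
Product: 6 (4S)-4-[(4R)-2,2-dimethyl-1,3-dioxolan-4-yl]pentan-1-ol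
Conditions: O3, CH2Cl2–MeOH, −78 °C; then NaBH4, −78 °C to rt
Reagents that add atoms: ozone, [O-][O+]=O
Why: Ozonolysis of the only olefin with reductive work-up removes the isopropylidene terminus and should deliver C9 as a primary alcohol, the acetonide being inert.

Step 5
Reactants: 6 (4S)-4-[(4R)-2,2-dimethyl-1,3-dioxolan-4-yl]pentan-1-ol
Product: 7 (4R)-4-[(2S)-5-bromopentan-2-yl]-2,2-dimethyl-1,3-dioxolane
Conditions: CBr4, PPh3, CH2Cl2, 0 °C
Reagents that add atoms: carbon tetrabromide, BrC(Br)(Br)Br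
Why: Appel bromination converts the primary alcohol into the bromide under neutral conditions that spare the acetonide.

**Fragment B (C5–C8) and union with fragment A**

Step 6
Reactants: 8 (R)-α-hydroxy-γ-butyrolactone
Product: 9 (2R)-2,4-dihydroxy-N-methoxy-N-methylbutanamide
Conditions: MeNH(OMe)·HCl, Me3Al, CH2Cl2, 0 °C to rt; used crude
Reagents that add atoms: N,O-dimethylhydroxylamine hydrochloride, CNOC.Cl
Why: Weinreb aminolysis of the lactone by the aluminium amide opens the ring without touching the carbinol centre, which becomes C7 (R).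

Step 7
Reactants: 9 (2R)-2,4-dihydroxy-N-methoxy-N-methylbutanamide
Product: 10 (2R)-2,4-bis[(tert-butyldimethylsilyl)oxy]-N-methoxy-N-methylbutanamide
Conditions: TBSCl, imidazole, DMF, rt
Reagents that add atoms: tert-butyldimethylsilyl chloride, CC(C)(C)[Si](C)(C)Cl
Why: Silylation of both hydroxyls blocks relactonisation and protects C5–OH and C7–OH for the Grignard step.

Step 8
Reactants: 7 (4R)-4-[(2S)-5-bromopentan-2-yl]-2,2-dimethyl-1,3-dioxolane; 10 (2R)-2,4-bis[(tert-butyldimethylsilyl)oxy]-N-methoxy-N-methylbutanamide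
Product: 12 (3R,8S)-1,3-bis[(tert-butyldimethylsilyl)oxy]-8-[(4R)-2,2-dimethyl-1,3-dioxolan-4-yl]nonan-4-one, via Grignard reagent 11 (not isolated)
Conditions: Mg, THF, 40 °C; then 10, THF, 0 °C
Reagents that add atoms: none
Why: Weinreb ketone synthesis forms the C8–C9 bond; the chelated tetrahedral intermediate prevents over-addition and the low temperature prevents enolisation at C7.

Step 9
Reactants: 12 (3R,8S)-1,3-bis[(tert-butyldimethylsilyl)oxy]-8-[(4R)-2,2-dimethyl-1,3-dioxolan-4-yl]nonan-4-one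
Product: 13 (3R,8S)-1,3-bis[(tert-butyldimethylsilyl)oxy]-8-[(4R)-2,2-dimethyl-1,3-dioxolan-4-yl]-4-methylidenenonane
Conditions: Ph3PCH3Br, KOtBu, THF, 0 °C
Reagents that add atoms: methyltriphenylphosphonium bromide, C[P+](c1ccccc1)(c1ccccc1)c1ccccc1.[Br-]
Why: Wittig methylenation installs the C8 exocyclic methylene, and low temperature should keep the adjacent C7 silyloxy centre from epimerising.

Step 10
Reactants: 13 (3R,8S)-1,3-bis[(tert-butyldimethylsilyl)oxy]-8-[(4R)-2,2-dimethyl-1,3-dioxolan-4-yl]-4-methylidenenonane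
Product: 14 (3R,8S)-3-[(tert-butyldimethylsilyl)oxy]-8-[(4R)-2,2-dimethyl-1,3-dioxolan-4-yl]-4-methylidenenonan-1-ol
Conditions: HF·pyridine, pyridine, THF, 0 °C
Reagents that add atoms: none
Why: Selective desilylation: buffered HF·pyridine removes the unhindered primary silyl ether much faster than the secondary allylic one and leaves the acetonide intact.

Step 11
Reactants: 14 (3R,8S)-3-[(tert-butyldimethylsilyl)oxy]-8-[(4R)-2,2-dimethyl-1,3-dioxolan-4-yl]-4-methylidenenonan-1-ol
Product: 15 (4R)-4-[(2S,7R)-7-[(tert-butyldimethylsilyl)oxy]-9-iodo-6-methylidenenonan-2-yl]-2,2-dimethyl-1,3-dioxolane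
Conditions: I2, PPh3, imidazole, CH2Cl2, 0 °C
Reagents that add atoms: iodine, II
Why: Appel-type iodination turns the primary alcohol into the C5 iodide needed for the later zinc insertion.

Step 12
Reactants: 15 (4R)-4-[(2S,7R)-7-[(tert-butyldimethylsilyl)oxy]-9-iodo-6-methylidenenonan-2-yl]-2,2-dimethyl-1,3-dioxolane
Product: 16 (2R,3S,8R)-8-[(tert-butyldimethylsilyl)oxy]-10-iodo-3-methyl-7-methylidenedecane-1,2-diol
Conditions: PPTS (cat.), MeOH, 40 °C
Reagents that add atoms: none
Why: Acid-catalysed methanolysis (transketalisation) of the terminal acetonide frees the C13/C14 diol while the secondary TBS ether and the iodide should persist.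

Step 13
Reactants: 16 (2R,3S,8R)-8-[(tert-butyldimethylsilyl)oxy]-10-iodo-3-methyl-7-methylidenedecane-1,2-diol
Product: 17 (2R,3S,8R)-8-[(tert-butyldimethylsilyl)oxy]-2-hydroxy-10-iodo-3-methyl-7-methylidenedecanal
Conditions: TEMPO (10 mol%), NCS, Bu4NCl, CH2Cl2/aq. NaHCO3–K2CO3 (pH 8.6), rt; used crude
Reagents that add atoms: none
Why: TEMPO-catalysed oxidation with NCS is selective for the primary hydroxyl and gives the α-hydroxy aldehyde, used at once to avoid dimerisation and epimerisation at C13.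

**Fragment W (C1–C4, C15–C17)**

Step 14
Reactants: 18 pent-3-yn-1-ol
Product: 20 (3E)-4-iodopent-3-en-1-ol, via alkenylzirconocene 19 (not isolated)
Conditions: Cp2Zr(H)Cl (2.5 equiv), THF, rt to 40 °C; then I2, 0 °C
Reagents that add atoms: iodine, II
Why: Hydrozirconation–iodination: syn addition of Zr–H should place zirconium on the less hindered methyl-bearing alkyne carbon (excess reagent allows equilibration), and iodinolysis with retention gives the E-alkenyl iodide.

Step 15
Reactants: 20 (3E)-4-iodopent-3-en-1-ol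
Product: 21 (3E)-4-iodopent-3-enal
Conditions: Dess–Martin periodinane, NaHCO3, CH2Cl2, 0 °C; used crude
Reagents that add atoms: none
Why: Dess–Martin oxidation under buffered, non-basic conditions should give the β,γ-unsaturated aldehyde without migration of the double bond.

Step 16
Reactants: 21 (3E)-4-iodopent-3-enal; 22 methyl propiolate
Product: 24 methyl (5E)-3-hydroxy-6-iodo-2-methylidenehept-5-enoate (racemic), via α-aluminoacrylate 23 (not isolated)
Conditions: 22, DIBAL-H, NMO, THF, 0 °C; then 21, 0 °C to rt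
Reagents that add atoms: none
Why: Vinylalumination (hydroalumination of the propiolate to the α-aluminoacrylate, then carbonyl addition) gives the Morita–Baylis–Hillman-type adduct without the amine base that would isomerise the aldehyde; the racemic carbinol centre is destroyed in step 17.

Step 17
Reactants: 24 methyl (5E)-3-hydroxy-6-iodo-2-methylidenehept-5-enoate
Product: 25 methyl (2Z,5E)-2-(bromomethyl)-6-iodohepta-2,5-dienoate
Conditions: NBS, Me2S, CH2Cl2, 0 °C to rt
Reagents that add atoms: N-bromosuccinimide, O=C1CCC(=O)N1Br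
Why: Bromination with allylic transposition (SN2′ on the alkoxysulfonium intermediate) should give the thermodynamically preferred 2Z bromide, in which C2 is cis to CH2Br.

**Union, ring closure and endgame**

Step 18
Reactants: 17 (2R,3S,8R)-8-[(tert-butyldimethylsilyl)oxy]-2-hydroxy-10-iodo-3-methyl-7-methylidenedecanal; 25 methyl (2Z,5E)-2-(bromomethyl)-6-iodohepta-2,5-dienoate
Product: 28 (4S,5R)-5-[(1R,2S,7R)-7-[(tert-butyldimethylsilyl)oxy]-1-hydroxy-9-iodo-2-methyl-6-methylidenenonyl]-4-[(2E)-3-iodobut-2-en-1-yl]-3-methylideneoxolan-2-one, via allylindium reagent 26 (not isolated), via hydroxy ester 27 (not isolated)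
Conditions: In powder, THF–H2O (1:1), rt; then TsOH·H2O (cat.), CH2Cl2, rt
Reagents that add atoms: none
Why: Indium-mediated Barbier allylation then acid lactonisation: the allylindium attacks through its γ-carbon (C1); chelation of indium between the aldehyde and the free C13 hydroxyl should give the 13,14-syn diol (C14 R); the Z reagent in a closed chair transition state should give the 14,1-syn adduct (C1 S), which closes onto the C14 hydroxyl to the cis-disubstituted γ-lactone.

Step 19
Reactants: 28 (the C13-hydroxy lactone)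
Product: 29 (4S,5R)-5-[(1R,2S,7R)-1,7-bis[(tert-butyldimethylsilyl)oxy]-9-iodo-2-methyl-6-methylidenenonyl]-4-[(2E)-3-iodobut-2-en-1-yl]-3-methylideneoxolan-2-one
Conditions: TBSOTf, 2,6-lutidine, CH2Cl2, −78 °C
Reagents that add atoms: tert-butyldimethylsilyl triflate, CC(C)(C)[Si](C)(C)OS(=O)(=O)C(F)(F)F
Why: Silylation protects the hindered C13 hydroxyl, whose proton would otherwise quench the alkylzinc reagent.

Step 20
Reactants: 29 (the bis-silyl diiodide)
Product: 31 (1S,3E,7R,12S,13R,14R)-7,13-bis[(tert-butyldimethylsilyl)oxy]cembra-3,8(19),15(17)-trien-16,14-olide, via alkylzinc iodide 30 (not isolated)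
Conditions: Zn dust (TMSCl/BrCH2CH2Br-activated), LiCl, THF, 25 °C; then syringe-pump addition to Pd(PPh3)4 (10 mol%), THF, 55 °C, final 1 mM
Reagents that add atoms: none
Why: Zinc should insert selectively into the primary C5–I bond (alkenyl iodides are inert to LiCl-activated zinc at 25 °C); zerovalent palladium then adds oxidatively to the C4–I bond with retention, the tethered alkylzinc transmetalates, and reductive elimination forges the C4–C5 sp2–sp3 bond. The closest known reaction type is the alkyl–alkenyl Negishi coupling, used here intramolecularly in the manner of macrocyclic B-alkyl Suzuki–Miyaura closures. The 14-membered carbocycle closes end-to-end through a 15-membered palladacycle that contracts on reductive elimination, leaving the C3=C4 double bond endocyclic. No stereocentre is created; the E geometry fixed in step 14 is transferred stereospecifically and later decides the trans relationship of C2 and C5 across the oxirane. Ring closure must win over oligomerisation and protodezincation, which slow addition at high dilution and the silylated C13 hydroxyl should secure; the alkenylpalladium cannot attack the lactone methylene because in the E isomer palladium sits trans to the C2 tether, so 5-exo carbopalladation is geometrically impossible.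

Step 21
Reactants: 31 (the bis-silyl macrocycle)
Product: 32 (1S,3E,7R,12S,13R,14R)-7,13-dihydroxycembra-3,8(19),15(17)-trien-16,14-olide
Conditions: HF·pyridine, pyridine, THF, 0 °C to rt
Reagents that add atoms: none
Why: Fluoride-mediated desilylation with buffered HF·pyridine should remove both secondary TBS ethers without opening the lactone or adding to the methylene lactone.

Step 22
Reactants: 32 (the macrocyclic diol)
Product: 33 CNP0124069.1, (1S,3R,4R,7R,12S,13R,14R)-3,4-epoxy-7,13-dihydroxycembra-8(19),15(17)-dien-16,14-olide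
Conditions: Shi ketone (D-fructose-derived, 0.3 equiv), Oxone, K2CO3, Bu4NHSO4, MeCN–CH2(OMe)2/aq. Na2B4O7 buffer, 0 °C
Reagents that add atoms: Oxone (potassium peroxymonosulfate, KHSO5), [K+].[O-]S(=O)(=O)OO
Why: Shi asymmetric epoxidation: the chiral dioxirane should attack the electron-rich trisubstituted E-olefin (the 1,1-disubstituted and the electron-poor olefins react far more slowly) through the spiro transition state on the face that gives the (3R,4R) trans-epoxide, both new centres being set by the catalyst.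

**Compound list**

1 | (S)-citronellal | CC(C)=CCC[C@H](C)CC=O | starting material
2 | (2R,3S)-3,7-dimethyl-2-[(phenylamino)oxy]oct-6-enal | CC(C)=CCC[C@H](C)[C@@H](ONc1ccccc1)C=O | intermediate
3 | (2R,3S)-3,7-dimethyl-2-[(phenylamino)oxy]oct-6-en-1-ol | CC(C)=CCC[C@H](C)[C@@H](ONc1ccccc1)CO | intermediate
4 | (2R,3S)-3,7-dimethyloct-6-ene-1,2-diol | CC(C)=CCC[C@H](C)[C@@H](O)CO | intermediate
5 | (4R)-2,2-dimethyl-4-[(2S)-6-methylhept-5-en-2-yl]-1,3-dioxolane | CC(C)=CCC[C@H](C)[C@@H]1COC(C)(C)O1 | intermediate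
6 | (4S)-4-[(4R)-2,2-dimethyl-1,3-dioxolan-4-yl]pentan-1-ol | OCCC[C@H](C)[C@@H]1COC(C)(C)O1 | intermediate
7 | (4R)-4-[(2S)-5-bromopentan-2-yl]-2,2-dimethyl-1,3-dioxolane | BrCCC[C@H](C)[C@@H]1COC(C)(C)O1 | intermediate
8 | (R)-α-hydroxy-γ-butyrolactone, (3R)-3-hydroxyoxolan-2-one | O=C1OCC[C@H]1O | starting material
9 | (2R)-2,4-dihydroxy-N-methoxy-N-methylbutanamide | OCC[C@@H](O)C(=O)N(C)OC | intermediate
10 | (2R)-2,4-bis[(tert-butyldimethylsilyl)oxy]-N-methoxy-N-methylbutanamide | CC(C)(C)[Si](C)(C)OCC[C@@H](O[Si](C)(C)C(C)(C)C)C(=O)N(C)OC | intermediate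
11 | {(4S)-4-[(4R)-2,2-dimethyl-1,3-dioxolan-4-yl]pentyl}magnesium bromide | Br[Mg]CCC[C@H](C)[C@@H]1COC(C)(C)O1 | intermediate
12 | (3R,8S)-1,3-bis[(tert-butyldimethylsilyl)oxy]-8-[(4R)-2,2-dimethyl-1,3-dioxolan-4-yl]nonan-4-one | CC(C)(C)[Si](C)(C)OCC[C@@H](O[Si](C)(C)C(C)(C)C)C(=O)CCC[C@H](C)[C@@H]1COC(C)(C)O1 | intermediate
13 | (3R,8S)-1,3-bis[(tert-butyldimethylsilyl)oxy]-8-[(4R)-2,2-dimethyl-1,3-dioxolan-4-yl]-4-methylidenenonane | CC(C)(C)[Si](C)(C)OCC[C@@H](O[Si](C)(C)C(C)(C)C)C(=C)CCC[C@H](C)[C@@H]1COC(C)(C)O1 | intermediate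
14 | (3R,8S)-3-[(tert-butyldimethylsilyl)oxy]-8-[(4R)-2,2-dimethyl-1,3-dioxolan-4-yl]-4-methylidenenonan-1-ol | OCC[C@@H](O[Si](C)(C)C(C)(C)C)C(=C)CCC[C@H](C)[C@@H]1COC(C)(C)O1 | intermediate
15 | (4R)-4-[(2S,7R)-7-[(tert-butyldimethylsilyl)oxy]-9-iodo-6-methylidenenonan-2-yl]-2,2-dimethyl-1,3-dioxolane | ICC[C@@H](O[Si](C)(C)C(C)(C)C)C(=C)CCC[C@H](C)[C@@H]1COC(C)(C)O1 | intermediate
16 | (2R,3S,8R)-8-[(tert-butyldimethylsilyl)oxy]-10-iodo-3-methyl-7-methylidenedecane-1,2-diol | ICC[C@@H](O[Si](C)(C)C(C)(C)C)C(=C)CCC[C@H](C)[C@@H](O)CO | intermediate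
17 | (2R,3S,8R)-8-[(tert-butyldimethylsilyl)oxy]-2-hydroxy-10-iodo-3-methyl-7-methylidenedecanal | ICC[C@@H](O[Si](C)(C)C(C)(C)C)C(=C)CCC[C@H](C)[C@@H](O)C=O | intermediate
18 | pent-3-yn-1-ol | CC#CCCO | starting material
19 | E-alkenylzirconocene chloride from 18, zirconium on C4 and trans to the chain, hydroxyl as its zirconocene alkoxide | C/C(=C\CCO[Zr](Cl)(C1C=CC=C1)C1C=CC=C1)[Zr](Cl)(C1C=CC=C1)C1C=CC=C1 | intermediate
20 | (3E)-4-iodopent-3-en-1-ol | OCC/C=C(\C)I | intermediate
21 | (3E)-4-iodopent-3-enal | O=CC/C=C(\C)I | intermediate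
22 | methyl propiolate | C#CC(=O)OC | starting material
23 | [1-(methoxycarbonyl)ethenyl]diisobutylaluminium | C=C(C(=O)OC)[Al](CC(C)C)CC(C)C | intermediate
24 | methyl (5E)-3-hydroxy-6-iodo-2-methylidenehept-5-enoate (racemic) | COC(=O)C(=C)C(O)C/C=C(\C)I | intermediate
25 | methyl (2Z,5E)-2-(bromomethyl)-6-iodohepta-2,5-dienoate | COC(=O)/C(CBr)=C/C/C=C(\C)I | intermediate
26 | [(2Z,5E)-6-iodo-2-(methoxycarbonyl)hepta-2,5-dien-1-yl]indium (monovalent indium) | COC(=O)/C(C[In])=C/C/C=C(\C)I | intermediate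
27 | methyl (3S,4R,5R,6S,11R)-11-[(tert-butyldimethylsilyl)oxy]-4,5-dihydroxy-13-iodo-3-[(2E)-3-iodobut-2-en-1-yl]-6-methyl-2,10-dimethylidenetridecanoate | ICC[C@@H](O[Si](C)(C)C(C)(C)C)C(=C)CCC[C@H](C)[C@@H](O)[C@H](O)[C@@H](C/C=C(\C)I)C(=C)C(=O)OC | intermediate
28 | (4S,5R)-5-[(1R,2S,7R)-7-[(tert-butyldimethylsilyl)oxy]-1-hydroxy-9-iodo-2-methyl-6-methylidenenonyl]-4-[(2E)-3-iodobut-2-en-1-yl]-3-methylideneoxolan-2-one | ICC[C@@H](O[Si](C)(C)C(C)(C)C)C(=C)CCC[C@H](C)[C@@H](O)[C@@H]1OC(=O)C(=C)[C@@H]1C/C=C(\C)I | intermediate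
29 | (4S,5R)-5-[(1R,2S,7R)-1,7-bis[(tert-butyldimethylsilyl)oxy]-9-iodo-2-methyl-6-methylidenenonyl]-4-[(2E)-3-iodobut-2-en-1-yl]-3-methylideneoxolan-2-one | ICC[C@@H](O[Si](C)(C)C(C)(C)C)C(=C)CCC[C@H](C)[C@@H](O[Si](C)(C)C(C)(C)C)[C@@H]1OC(=O)C(=C)[C@@H]1C/C=C(\C)I | intermediate
30 | alkylzinc iodide of 29 (C5–ZnI) | I[Zn]CC[C@@H](O[Si](C)(C)C(C)(C)C)C(=C)CCC[C@H](C)[C@@H](O[Si](C)(C)C(C)(C)C)[C@@H]1OC(=O)C(=C)[C@@H]1C/C=C(\C)I | intermediate
31 | (1S,3E,7R,12S,13R,14R)-7,13-bis[(tert-butyldimethylsilyl)oxy]cembra-3,8(19),15(17)-trien-16,14-olide | C=C1CCC[C@H](C)[C@@H](O[Si](C)(C)C(C)(C)C)[C@@H]2OC(=O)C(=C)[C@@H]2C/C=C(\C)CC[C@H]1O[Si](C)(C)C(C)(C)C | intermediate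
32 | (1S,3E,7R,12S,13R,14R)-7,13-dihydroxycembra-3,8(19),15(17)-trien-16,14-olide | C=C1CCC[C@H](C)[C@@H](O)[C@@H]2OC(=O)C(=C)[C@@H]2C/C=C(\C)CC[C@H]1O | intermediate
33 | CNP0124069.1, (1S,3R,4R,7R,12S,13R,14R)-3,4-epoxy-7,13-dihydroxycembra-8(19),15(17)-dien-16,14-olide | C=C1CCC[C@H](C)[C@@H](O)[C@@H]2OC(=O)C(=C)[C@@H]2C[C@H]2O[C@]2(C)CC[C@H]1O | target

**Totals**

Total step count: 22. Longest linear sequence: 16 steps (steps 1–5, 8–13, 18–22).

**Steps most likely to fail**

Step 20 (key macrocyclisation). Intermolecular coupling to oligomers, or protonolysis of the alkylzinc before transmetalation, may outrun closure of the 14-membered ring. The fallback sets out from 29 and returns at 31 without a preformed organometallic: a nickel-catalysed reductive cross-electrophile macrocyclisation (NiBr2·glyme, 4,4′-di-tert-butyl-2,2′-bipyridine, Mn powder, NaI, DMA, high dilution). Here the alkenyl iodide adds to nickel and the C5 radical generated from the alkyl iodide is captured at the metal before C4–C5 reductive elimination. No new compound is formed on the way.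

Step 18 (Barbier union). Chelate control may be lost in the aqueous medium, giving poor facial selectivity at C14, or the α-hydroxy aldehyde may self-condense before it is allylated. The fallback sets out from 16 and replaces substrate control by ligand control. Diol 16 is silylated (TBSCl, imidazole) to the tris-silyl ether F1. Its primary silyl ether is removed (HF·pyridine, pyridine) to give the primary alcohol F2, which is oxidised (Dess–Martin periodinane) to the α-silyloxy aldehyde F3. Bromide 25 is then added in a catalytic asymmetric chromium-mediated Nozaki–Hiyama-type 2-(alkoxycarbonyl)allylation (CrCl2, chiral oxazoline–sulfonamide ligand, Mn, TMSCl, then dilute acid), the ligand enantiomer being chosen to override the Felkin preference, to give the hydroxy ester F4. Acid lactonisation (TsOH) of F4 gives 29, where the route is rejoined.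

Step 22 (final epoxidation). The conformational bias of the macrocycle may override the catalyst and deliver oxygen to the wrong face, or the allylic alcohol and exocyclic olefin may be oxidised competitively. The fallback sets out from 31 and uses the intrinsic bias instead of fighting it. NBS in aqueous THF should form the bromonium ion on the intrinsically preferred face and water opens it anti at the tertiary C4, giving the bromohydrin F5. DBU in CH2Cl2 closes the oxirane with inversion at C3, so that oxygen ends on the face opposite to the one a direct epoxidation would choose, giving the bis-silyl epoxide F6. Buffered HF·pyridine then removes the silyl ethers to give 33.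

**Further compounds**

F0 | step 20 | none | none
F1 | step 18 | (2R,3S,8R)-1,2,8-tris[(tert-butyldimethylsilyl)oxy]-10-iodo-3-methyl-7-methylidenedecane | ICC[C@@H](O[Si](C)(C)C(C)(C)C)C(=C)CCC[C@H](C)[C@@H](O[Si](C)(C)C(C)(C)C)CO[Si](C)(C)C(C)(C)C
F2 | step 18 | (2R,3S,8R)-2,8-bis[(tert-butyldimethylsilyl)oxy]-10-iodo-3-methyl-7-methylidenedecan-1-ol | ICC[C@@H](O[Si](C)(C)C(C)(C)C)C(=C)CCC[C@H](C)[C@@H](O[Si](C)(C)C(C)(C)C)CO
F3 | step 18 | (2R,3S,8R)-2,8-bis[(tert-butyldimethylsilyl)oxy]-10-iodo-3-methyl-7-methylidenedecanal | ICC[C@@H](O[Si](C)(C)C(C)(C)C)C(=C)CCC[C@H](C)[C@@H](O[Si](C)(C)C(C)(C)C)C=O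
F4 | step 18 | methyl (3S,4R,5R,6S,11R)-5,11-bis[(tert-butyldimethylsilyl)oxy]-4-hydroxy-13-iodo-3-[(2E)-3-iodobut-2-en-1-yl]-6-methyl-2,10-dimethylidenetridecanoate | ICC[C@@H](O[Si](C)(C)C(C)(C)C)C(=C)CCC[C@H](C)[C@@H](O[Si](C)(C)C(C)(C)C)[C@H](O)[C@@H](C/C=C(\C)I)C(=C)C(=O)OC
F5 | step 22 | (1S,3S,4R,7R,12S,13R,14R)-3-bromo-7,13-bis[(tert-butyldimethylsilyl)oxy]-4-hydroxycembra-8(19),15(17)-dien-16,14-olide | C=C1CCC[C@H](C)[C@@H](O[Si](C)(C)C(C)(C)C)[C@@H]2OC(=O)C(=C)[C@@H]2C[C@H](Br)[C@](C)(O)CC[C@H]1O[Si](C)(C)C(C)(C)C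
F6 | step 22 | (1S,3R,4R,7R,12S,13R,14R)-7,13-bis[(tert-butyldimethylsilyl)oxy]-3,4-epoxycembra-8(19),15(17)-dien-16,14-olide | C=C1CCC[C@H](C)[C@@H](O[Si](C)(C)C(C)(C)C)[C@@H]2OC(=O)C(=C)[C@@H]2C[C@H]2O[C@]2(C)CC[C@H]1O[Si](C)(C)C(C)(C)C
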